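The route rests on the bond between the two carbinol carbons of the side-chain diol: the tertiary C(OH)(CH3) linked by CH2 to C5 of the γ-lactone ring and the secondary CH(OH) carrying CH2–O–C7 of the coumarin ring. Both are acceptor carbons; the secondary one would expel aryloxide if metalated, so it stays an aldehyde, and the tertiary one is polarity-reversed as an alkenylchromium made from a 2-iodoallyl lactone, whose exo-methylene stands for the later CH3 and OH. One Ni/Cr coupling joins the unprotected halves, forms this bond and sets the secondary carbinol; the allylic hydroxyl then steers epoxidation at the tertiary carbon. Precursors: vinyl iodide 10 and aldehyde 14.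

Key step: step 8

Remark: the carbinol carbon made in step 8 keeps one geometry throughout; its CIP label is S in 15 and R from 16 on only because substituent priorities change.

Step 1
Reactants: 1 (R)-epichlorohydrin; 2 (1-bromoethenyl)trimethylsilane
Product: 4 (2R)-1-chloro-4-(trimethylsilyl)pent-4-en-2-ol, via vinyl Grignard reagent 3 (not isolated)
Conditions: 2, Mg, THF, reflux; then CuI (10 mol %), 1, −30 → 0 °C; aqueous work-up
Reagents that add atoms: none
Why: Copper-catalysed Grignard ring-opening of the epoxide (SN2 at the unsubstituted oxirane CH2) leaves the C–O stereocentre of 1 untouched, and the primary chloride is not displaced at low temperature.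

Step 2
Reactants: 4; 5 diethyl malonate
Product: 7 ethyl (5S)-2-oxo-5-[2-(trimethylsilyl)prop-2-en-1-yl]oxolane-3-carboxylate (both C3 epimers), via epoxide 6 (not isolated)
Conditions: NaOEt (2 equiv), EtOH, reflux; then aq. HCl
Reagents that add atoms: none
Why: Malonic ester γ-lactone synthesis: ethoxide closes the chlorohydrin to epoxide 6, the malonate anion opens it at CH2 and the alkoxide lactonises onto one ester, none of which touches the carbinol centre, which becomes C5 (S) of the lactone.

Step 3
Reactants: 7
Product: 8 (5S)-5-[2-(trimethylsilyl)prop-2-en-1-yl]oxolan-2-one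
Conditions: LiCl, H2O (2 equiv), DMSO, 150 °C
Reagents that add atoms: none
Why: Krapcho dealkoxycarbonylation (chloride attack on the ethyl group, loss of CO2, protonation) removes the activating ester without affecting C5 or the vinylsilane.

Step 4
Reactants: 8
Product: 9 (3R,5S)-3-methyl-5-[2-(trimethylsilyl)prop-2-en-1-yl]oxolan-2-one
Conditions: LDA, THF, −78 °C; MeI, −78 → −40 °C
Reagents that add atoms: iodomethane, CI
Why: Lactone enolate alkylation in which iodomethane approaches the planar enolate anti to the C5 substituent (1,3-induction), so the trans-(3R,5S) lactone should be the major isomer and the cis isomer is removed by chromatography.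

Step 5
Reactants: 9
Product: 10 (3R,5S)-5-(2-iodoprop-2-en-1-yl)-3-methyloxolan-2-one
Conditions: N-iodosuccinimide, MeCN/ClCH2CN (4:1), 0 °C → rt
Reagents that add atoms: N-iodosuccinimide, O=C1CCC(=O)N1I
Why: Electrophilic ipso-iododesilylation of the 2-silyl-1-alkene gives the 2-iodo-1-alkene regiospecifically and leaves both stereocentres untouched.

Step 6
Reactants: 11 umbelliferone; 12 2-bromoethanol
Product: 13 7-(2-hydroxyethoxy)-2H-chromen-2-one
Conditions: K2CO3, DMF, 80 °C
Reagents that add atoms: none
Why: Williamson ether synthesis on the acidic 7-hydroxyl of the coumarin (phenoxide SN2 on the primary bromide).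

Step 7
Reactants: 13
Product: 14 [(2-oxo-2H-chromen-7-yl)oxy]acetaldehyde
Conditions: Dess–Martin periodinane, CH2Cl2, 0 °C → rt; used at once
Reagents that add atoms: none
Why: Dess–Martin oxidation stops at the aldehyde and is run without water, so the hydration-prone α-aryloxy aldehyde should be obtained anhydrous for step 8.

Step 8
Reactants: 10; 14
Product: 15 (3R,5S)-5-[(3S)-3-hydroxy-2-methylidene-4-[(2-oxo-2H-chromen-7-yl)oxy]butyl]-3-methyloxolan-2-one
Conditions: CrCl2 (3 equiv), chiral 2-(2-sulfonamidophenyl)oxazoline ligand (3.3 equiv, antipode chosen to give the 3S alcohol), Et3N (3.3 equiv), NiCl2 (5 mol %), THF, rt; aqueous work-up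
Reagents that add atoms: none
Why: Ni(0) inserts into the C(sp2)–I bond of 10, the alkenylnickel transmetalates to Cr(III), and the alkenylchromium(III) adds to the aldehyde of 14 inside the chiral ligand sphere (Nozaki–Hiyama–Kishi reaction). The closest known reaction type is the asymmetric Ni/Cr coupling of 2-iodo-1-alkenes with α-alkoxy aldehydes used for unions of polyether fragments. No ring is closed. The new carbinol stereocentre is set by the ligand (reagent control), because the aldehyde is achiral and the lactone stereocentres are too remote to bias the addition; the minor epimer is a diastereomer and should be separable. The step needs chemoselectivity for the aldehyde over the γ-lactone and the coumarin enoate and must not expel aryloxide: C–Cr(III) bonds do not attack esters, and the aryloxy-bearing carbon is next to the electrophilic, not the metalated, carbon, so no β-elimination path exists.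

Step 9
Reactants: 15
Product: 16 (3R,5S)-5-({(2S)-2-[(1R)-1-hydroxy-2-[(2-oxo-2H-chromen-7-yl)oxy]ethyl]oxiran-2-yl}methyl)-3-methyloxolan-2-one
Conditions: VO(acac)2 (5 mol %), t-BuOOH (1.5 equiv), 2,6-lutidine (cat.), CH2Cl2, 0 °C
Reagents that add atoms: tert-butyl hydroperoxide, CC(C)(C)OO
Why: Hydroxyl-directed vanadium-catalysed epoxidation delivers oxygen syn to the hydroxyl in the conformer that keeps the carbinol C–H, not CH2OAr, next to the alkene's 2-substituent (A(1,2) strain), which sets the quaternary centre as the erythro epoxy alcohol with the geometry of the target's tertiary carbinol, while the electron-poor coumarin alkene does not react.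

Step 10
Reactants: 16
Product: 18 (3R,5S)-5-[(2R,3R)-2,3-dihydroxy-2-methyl-4-[(2-oxo-2H-chromen-7-yl)oxy]butyl]-3-methyloxolan-2-one (target), via iodohydrin 17 (not isolated)
Conditions: MgI2, PhMe/Et2O, −60 → 0 °C; then Bu3SnH, AIBN (cat.), 80 °C
Reagents that add atoms: none
Why: Chelation-controlled iodide opening then radical dehalogenation: magnesium bridges the carbinol oxygen and the oxirane so that iodide attacks the unhindered oxirane CH2 (SN2), and the tin hydride chain replaces iodine by hydrogen, turning that CH2 into the methyl group without touching any stereocentre.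

Compound list
1 | (R)-epichlorohydrin | ClC[C@H]1CO1 | starting material
2 | (1-bromoethenyl)trimethylsilane | C=C(Br)[Si](C)(C)C | starting material
3 | [1-(trimethylsilyl)ethenyl]magnesium bromide | C=C([Mg]Br)[Si](C)(C)C | intermediate
4 | (2R)-1-chloro-4-(trimethylsilyl)pent-4-en-2-ol | ClC[C@H](O)CC(=C)[Si](C)(C)C | intermediate
5 | diethyl malonate | CCOC(=O)CC(=O)OCC | starting material
6 | (2R)-2-[2-(trimethylsilyl)prop-2-en-1-yl]oxirane | C=C([Si](C)(C)C)C[C@@H]1CO1 | intermediate
7 | ethyl (5S)-2-oxo-5-[2-(trimethylsilyl)prop-2-en-1-yl]oxolane-3-carboxylate (both C3 epimers) | CCOC(=O)C1C[C@@H](CC(=C)[Si](C)(C)C)OC1=O | intermediate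
8 | (5S)-5-[2-(trimethylsilyl)prop-2-en-1-yl]oxolan-2-one | O=C1CC[C@@H](CC(=C)[Si](C)(C)C)O1 | intermediate
9 | (3R,5S)-3-methyl-5-[2-(trimethylsilyl)prop-2-en-1-yl]oxolan-2-one | C[C@@H]1C[C@@H](CC(=C)[Si](C)(C)C)OC1=O | intermediate
10 | (3R,5S)-5-(2-iodoprop-2-en-1-yl)-3-methyloxolan-2-one | C[C@@H]1C[C@@H](CC(I)=C)OC1=O | intermediate
11 | umbelliferone (7-hydroxy-2H-chromen-2-one) | O=c1ccc2ccc(O)cc2o1 | starting material
12 | 2-bromoethanol | OCCBr | starting material
13 | 7-(2-hydroxyethoxy)-2H-chromen-2-one | OCCOc1ccc2ccc(=O)oc2c1 | intermediate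
14 | [(2-oxo-2H-chromen-7-yl)oxy]acetaldehyde | O=CCOc1ccc2ccc(=O)oc2c1 | intermediate
15 | (3R,5S)-5-[(3S)-3-hydroxy-2-methylidene-4-[(2-oxo-2H-chromen-7-yl)oxy]butyl]-3-methyloxolan-2-one | C[C@@H]1C[C@@H](CC(=C)[C@H](O)COc2ccc3ccc(=O)oc3c2)OC1=O | intermediate
16 | (3R,5S)-5-({(2S)-2-[(1R)-1-hydroxy-2-[(2-oxo-2H-chromen-7-yl)oxy]ethyl]oxiran-2-yl}methyl)-3-methyloxolan-2-one | C[C@@H]1C[C@@H](C[C@]2(CO2)[C@H](O)COc3ccc4ccc(=O)oc4c3)OC1=O | intermediate
17 | (3R,5S)-5-[(2R,3R)-2,3-dihydroxy-2-(iodomethyl)-4-[(2-oxo-2H-chromen-7-yl)oxy]butyl]-3-methyloxolan-2-one | C[C@@H]1C[C@@H](C[C@@](CI)(O)[C@H](O)COc2ccc3ccc(=O)oc3c2)OC1=O | intermediate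
18 | (3R,5S)-5-[(2R,3R)-2,3-dihydroxy-2-methyl-4-[(2-oxo-2H-chromen-7-yl)oxy]butyl]-3-methyloxolan-2-one | C[C@@H]1C[C@@H](C[C@@](C)(O)[C@H](O)COc2ccc3ccc(=O)oc3c2)OC1=O | target

Total step count: 10. Longest linear sequence: 8 steps (steps 1–5, then 8–10).

Steps most likely to fail

Step 8. The ligand may give poor facial selectivity at the aldehyde, and the aldehyde may hydrate or oligomerise before it couples. The fallback sets out from 10 and 14 and comes back at 15. The coupling is run without chiral ligand (CrCl2, NiCl2 cat., DMSO, rt) and should give 15 together with its carbinol epimer (3R,5S)-5-[(3R)-3-hydroxy-2-methylidene-4-[(2-oxo-2H-chromen-7-yl)oxy]butyl]-3-methyloxolan-2-one F1. Dess–Martin oxidation of the mixture gives the enone (3R,5S)-3-methyl-5-[2-methylidene-3-oxo-4-[(2-oxo-2H-chromen-7-yl)oxy]butyl]oxolan-2-one F2. Corey–Bakshi–Shibata reduction with the (S)-methyl oxazaborolidine and catecholborane (toluene, −78 °C), the alkenyl group acting as the large substituent, should return 15, the stereocentre now being set by ketone reduction instead of by the coupling.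

Step 9. The A(1,2)-based facial selectivity may erode, and the acid-labile 2,2-disubstituted oxirane may be opened by the Lewis-acidic vanadium. The fallback sets out from 15 and comes back at 16. Osmium-catalysed dihydroxylation (OsO4 cat., NMO, acetone/H2O) should attack anti to the allylic hydroxyl and give the triol (3R,5S)-5-[(2S,3R)-2,3-dihydroxy-2-(hydroxymethyl)-4-[(2-oxo-2H-chromen-7-yl)oxy]butyl]-3-methyloxolan-2-one F3 with the same configuration at the quaternary carbon. Tin-mediated selective sulfonylation (Bu2SnO cat., TsCl, Et3N, CH2Cl2) gives the primary p-toluenesulfonate of this triol F4, and K2CO3 in MeCN closes the tertiary alkoxide onto the CH2OTs carbon to give 16.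

Step 10. The magnesium Lewis acid may ionise the tertiary oxirane carbon (iodide at the wrong carbon or a semipinacol shift) instead of permitting SN2 attack at CH2. The fallback sets out from 16 and comes back at 18. Phenylselenolate made from PhSeSePh and NaBH4 (EtOH, 0 °C → rt) opens the oxirane at CH2 without any Lewis acid to give the hydroxy selenide (3R,5S)-5-[(2R,3R)-2,3-dihydroxy-4-[(2-oxo-2H-chromen-7-yl)oxy]-2-[(phenylselanyl)methyl]butyl]-3-methyloxolan-2-one F5. Bu3SnH/AIBN (toluene, 80 °C) then cleaves the C–Se bond to give 18.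

Further compounds
F1 | step 8 | (3R,5S)-5-[(3R)-3-hydroxy-2-methylidene-4-[(2-oxo-2H-chromen-7-yl)oxy]butyl]-3-methyloxolan-2-one | C[C@@H]1C[C@@H](CC(=C)[C@@H](O)COc2ccc3ccc(=O)oc3c2)OC1=O
F2 | step 8 | (3R,5S)-3-methyl-5-[2-methylidene-3-oxo-4-[(2-oxo-2H-chromen-7-yl)oxy]butyl]oxolan-2-one | C[C@@H]1C[C@@H](CC(=C)C(=O)COc2ccc3ccc(=O)oc3c2)OC1=O
F3 | step 9 | (3R,5S)-5-[(2S,3R)-2,3-dihydroxy-2-(hydroxymethyl)-4-[(2-oxo-2H-chromen-7-yl)oxy]butyl]-3-methyloxolan-2-one | C[C@@H]1C[C@@H](C[C@@](CO)(O)[C@H](O)COc2ccc3ccc(=O)oc3c2)OC1=O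
F4 | step 9 | (2S,3R)-2,3-dihydroxy-2-{[(2S,4R)-4-methyl-5-oxooxolan-2-yl]methyl}-4-[(2-oxo-2H-chromen-7-yl)oxy]butyl 4-methylbenzenesulfonate | C[C@@H]1C[C@@H](C[C@@](COS(=O)(=O)c2ccc(C)cc2)(O)[C@H](O)COc2ccc3ccc(=O)oc3c2)OC1=O
F5 | step 10 | (3R,5S)-5-[(2R,3R)-2,3-dihydroxy-4-[(2-oxo-2H-chromen-7-yl)oxy]-2-[(phenylselanyl)methyl]butyl]-3-methyloxolan-2-one | C[C@@H]1C[C@@H](C[C@@](C[Se]c2ccccc2)(O)[C@H](O)COc2ccc3ccc(=O)oc3c2)OC1=O
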